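Ring B (C1'–C6') carries oxygen on C2', C4' and C6' and carbon on C1', C3' and C5', so it is cut into three ketene-level two-carbon units. C4'–C5' and C6'–C1' come from a cyclobutane-1,3-dione enol silyl ether, and C2'–C3' from 1-(triisopropylsilyloxy)propyne. One neutral thermal benzannulation forms C3'–C4' and C1'–C2', closes ring B, and fixes the bridge, the methyl group and all three oxygens without acid or base near the diarylmethane. The precursor is a 3-silyloxycyclobut-2-en-1-one whose C2 carries the finished ring A (butanoyl, methoxy, two methyls, silylated hydroxyl) through the future bridge CH2. Desilylation and butanoylation at C5' finish the target.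

Key step: step 8

Remark: the target has no stereocentre, so no configuration has to be set; 9 is written as its enol tautomer, transient 16 is racemic, and the only descriptor in the route is the double-bond geometry of transient 17.

Step 1
Reactants: 1 2,5-dimethylbenzene-1,3-diol; 2 butanoyl chloride
Product: 3 1-(2,4-dihydroxy-3,6-dimethylphenyl)butan-1-one
Conditions: AlCl3 (2.5 equiv), PhNO2, 0 °C → 50 °C; then ice/1 M HCl
Reagents that add atoms: none
Why: Friedel–Crafts acylation, in which the two open positions of 1 are equivalent (each ortho to one hydroxyl and para to the other) and the first acyl group deactivates the ring against a second acylation.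

Step 2
Reactants: 3 1-(2,4-dihydroxy-3,6-dimethylphenyl)butan-1-one
Product: 4 1-(2-hydroxy-4-methoxy-3,6-dimethylphenyl)butan-1-one
Conditions: MeI (1.1 equiv), K2CO3 (1.2 equiv), acetone, rt → 40 °C
Reagents that add atoms: iodomethane, CI
Why: Williamson etherification with one equivalent of MeI, selective because the 2-hydroxyl is tied up in a hydrogen bond to the ketone and flanked on both sides, whereas the 4-hydroxyl para to the carbonyl is the more acidic and the more accessible one.

Step 3
Reactants: 4 1-(2-hydroxy-4-methoxy-3,6-dimethylphenyl)butan-1-one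
Product: 5 1-[5-(chloromethyl)-2-hydroxy-4-methoxy-3,6-dimethylphenyl]butan-1-one
Conditions: (CH2O)n (excess), conc. HCl, HCl (g), AcOH, 40 °C
Reagents that add atoms: formaldehyde (as paraformaldehyde), C=O; hydrogen chloride, Cl
Why: Blanc chloromethylation at the only unsubstituted ring carbon, which is para to the free hydroxyl and ortho to the methoxy group, with excess formaldehyde and HCl keeping the benzylic chloride from alkylating unreacted 4.

Step 4
Reactants: 6 3-ethoxycyclobut-2-en-1-one
Product: 7 cyclobutane-1,3-dione
Conditions: 90% H2SO4, 0 °C, 20 min; poured on ice; continuous extraction (Et2O); used at once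
Reagents that add atoms: water, O
Why: Acid hydrolysis of a vinylogous ester (protonation on the carbonyl oxygen, addition of water at C3, loss of ethanol), carried out just before use because the dione decomposes slowly on storage.

Step 5
Reactants: 5 1-[5-(chloromethyl)-2-hydroxy-4-methoxy-3,6-dimethylphenyl]butan-1-one; 7 cyclobutane-1,3-dione
Product: 9 2-[(3-butanoyl-4-hydroxy-6-methoxy-2,5-dimethylphenyl)methyl]-3-hydroxycyclobut-2-en-1-one, via para-quinone methide 8 (not isolated)
Conditions: 7 (1.5 equiv), iPr2NEt (3 equiv), MeCN, 0 °C; 5 added slowly; rt; then 1 M HCl, acid–base extraction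
Reagents that add atoms: none
Why: 1,6-Conjugate addition of a 1,3-dicarbonyl enolate to a para-quinone methide, in which the base ionises the phenol of 5, chloride leaves to give 8, and the enolate of 7 adds through its central carbon, while any O-alkylated adduct can re-ionise to 8 so that the irreversible C–C bond formation should prevail.

Step 6
Reactants: 9 2-[(3-butanoyl-4-hydroxy-6-methoxy-2,5-dimethylphenyl)methyl]-3-hydroxycyclobut-2-en-1-one
Product: 10 2-({3-butanoyl-6-methoxy-2,5-dimethyl-4-[(triisopropylsilyl)oxy]phenyl}methyl)-3-[(triisopropylsilyl)oxy]cyclobut-2-en-1-one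
Conditions: iPr3SiOTf (2.3 equiv), 2,6-lutidine (3 equiv), CH2Cl2, −78 °C → rt; pentane, filtration, no aqueous work-up; used without chromatography
Reagents that add atoms: triisopropylsilyl trifluoromethanesulfonate, CC(C)[Si](C(C)C)(C(C)C)OS(=O)(=O)C(F)(F)F
Why: O-Silylation with a silyl triflate, in which the acidic enol and the phenol react while 2,6-lutidine is too weak a base to enolise the aryl ketone; triisopropylsilyl is chosen over a smaller silyl group because a vinylogous silyl ester would otherwise hydrolyse easily and could pass its silyl group to the phenol formed in step 8.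

Step 7
Reactants: 11 ethyl acetate
Product: 14 triisopropyl(prop-1-yn-1-yloxy)silane, via lithium 1,1-dibromoprop-1-en-2-olate 12 (not isolated), via lithium prop-1-yn-1-olate 13 (not isolated)
Conditions: CH2Br2, lithium 2,2,6,6-tetramethylpiperidide, THF, −78 °C; 11; LiN(SiMe3)2; n-BuLi, −78 °C → rt; iPr3SiCl, −78 °C → rt; distillation
Reagents that add atoms: dibromomethane, BrCBr; chlorotriisopropylsilane, CC(C)[Si](Cl)(C(C)C)C(C)C
Why: Kowalski ester homologation, in which LiCHBr2 adds to the ester, the derived dibromo enolate 12 undergoes bromine–lithium exchange and 1,2-shift to ynolate 13, and the bulky chlorosilane silylates 13 on oxygen and not on carbon.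

Step 8
Reactants: 10 2-(arylmethyl)-3-(triisopropylsilyloxy)cyclobut-2-en-1-one carrying ring A; 14 triisopropyl(prop-1-yn-1-yloxy)silane
Product: 19 1-[5-({4-hydroxy-3-methyl-2,6-bis[(triisopropylsilyl)oxy]phenyl}methyl)-4-methoxy-3,6-dimethyl-2-[(triisopropylsilyl)oxy]phenyl]butan-1-one, via silyloxyvinylketene 15 (not isolated), via vinylcyclobutenone 16 (not isolated), via dienylketene 17 (not isolated), via cyclohexadienone 18 (not isolated)
Conditions: 14 (1.5 equiv), degassed toluene (0.2 M), 80 °C then 110 °C, sealed vessel
Reagents that add atoms: none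
Why: Proposed new method: heat should open 10 by conrotatory 4π electrocyclic ring opening to the 1-silyloxyvinyl ketene 15, whose electrophilic ketene carbon (future C4') is attacked by the nucleophilic methyl-bearing carbon (C3') of 14 while the ketene alpha carbon (C1') closes onto the silyloxy carbon (C2'), a regioselective [2+2] cycloaddition that gives the 4-vinylcyclobutenone 16. A second 4π opening gives dienylketene 17, and ring B is closed by thermal disrotatory 6π electrocyclisation of the (3E) isomer, which re-forms the C4'–C5' bond and gives the six-membered dienone 18; enolisation then delivers phenol 19. The closest known reaction type is the Danheiser benzannulation of 3-alkyl- and 3-aryl-cyclobutenones with triisopropylsilyloxyalkynes to resorcinol monosilyl ethers; what lacks precedent is a cyclobutenone that is a vinylogous silyl ester, whose donor oxygen at C3 may raise the barrier of the first ring opening, although 4-hydroxy-2,3-dialkoxycyclobutenones made from squaric esters do open on heating in the Moore rearrangement. No stereocentre is created in 19, and the quaternary carbon of racemic 16 is lost when that ring opens, so nothing has to be controlled there. The one selectivity the step needs is the orientation of the ketene–alkyne [2+2], secured by the matched polarisation of the partners (the oxygen lone pair makes the alkyne beta carbon nucleophilic and the ketene carbonyl carbon is the only electrophilic site), while the bulky triisopropylsilyl caps on the ring A hydroxyl and on the enol oxygen keep both oxygens from adding to the ketenes or passing silicon on under neutral conditions.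

Step 9
Reactants: 19 tris(triisopropylsilyl) ether of the methylene-bridged biaryl
Product: 20 1-{2-hydroxy-4-methoxy-3,6-dimethyl-5-[(2,4,6-trihydroxy-3-methylphenyl)methyl]phenyl}butan-1-one
Conditions: Bu4NF (3.5 equiv), AcOH (3.5 equiv), degassed THF, 0 °C, argon
Reagents that add atoms: none
Why: Fluoride cleavage of aryl silyl ethers, fast because phenoxides are good leaving groups on silicon, with acetic acid buffering so that the electron-rich bridged polyphenol does not stand as a phenoxide, which limits oxidation and cleavage of the bridge.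

Step 10
Reactants: 20 1-{2-hydroxy-4-methoxy-3,6-dimethyl-5-[(2,4,6-trihydroxy-3-methylphenyl)methyl]phenyl}butan-1-one; 2 butanoyl chloride
Product: 21 1-{3-[(3-butanoyl-4-hydroxy-6-methoxy-2,5-dimethylphenyl)methyl]-2,4,6-trihydroxy-5-methylphenyl}butan-1-one
Conditions: 2 (1.1 equiv), AlCl3 (4 equiv), CH2Cl2/MeNO2, −20 °C → 0 °C (acylium preformed, 20 added last); then cold 1 M HCl
Reagents that add atoms: none
Why: Friedel–Crafts acylation at C5', the only unsubstituted aromatic carbon in the molecule and one flanked by two hydroxyls, run cold with the acylium ion preformed so that acylation should outrun acid-induced cleavage of the methylene bridge, while any aryl ester formed reverts by Fries migration or is cleaved on work-up.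

Compound list
1 | 2,5-dimethylbenzene-1,3-diol | Cc1cc(O)c(C)c(O)c1 | starting material
2 | butanoyl chloride | CCCC(Cl)=O | starting material
3 | 1-(2,4-dihydroxy-3,6-dimethylphenyl)butan-1-one | CCCC(=O)c1c(C)cc(O)c(C)c1O | intermediate
4 | 1-(2-hydroxy-4-methoxy-3,6-dimethylphenyl)butan-1-one | CCCC(=O)c1c(C)cc(OC)c(C)c1O | intermediate
5 | 1-[5-(chloromethyl)-2-hydroxy-4-methoxy-3,6-dimethylphenyl]butan-1-one | CCCC(=O)c1c(C)c(CCl)c(OC)c(C)c1O | intermediate
6 | 3-ethoxycyclobut-2-en-1-one | CCOC1=CC(=O)C1 | starting material
7 | cyclobutane-1,3-dione | O=C1CC(=O)C1 | intermediate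
8 | 2-butanoyl-5-methoxy-3,6-dimethyl-4-methylidenecyclohexa-2,5-dien-1-one (para-quinone methide, formed in the flask) | CCCC(=O)C1=C(C)C(=C)C(OC)=C(C)C1=O | intermediate
9 | 2-[(3-butanoyl-4-hydroxy-6-methoxy-2,5-dimethylphenyl)methyl]-3-hydroxycyclobut-2-en-1-one (enol form of the 2-substituted cyclobutane-1,3-dione) | CCCC(=O)c1c(C)c(CC2=C(O)CC2=O)c(OC)c(C)c1O | intermediate
10 | 2-({3-butanoyl-6-methoxy-2,5-dimethyl-4-[(triisopropylsilyl)oxy]phenyl}methyl)-3-[(triisopropylsilyl)oxy]cyclobut-2-en-1-one | CCCC(=O)c1c(C)c(CC2=C(O[Si](C(C)C)(C(C)C)C(C)C)CC2=O)c(OC)c(C)c1O[Si](C(C)C)(C(C)C)C(C)C | intermediate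
11 | ethyl acetate | CC(=O)OCC | starting material
12 | lithium 1,1-dibromoprop-1-en-2-olate (formed in the flask) | CC([O-])=C(Br)Br.[Li+] | intermediate
13 | lithium prop-1-yn-1-olate (formed in the flask) | CC#C[O-].[Li+] | intermediate
14 | triisopropyl(prop-1-yn-1-yloxy)silane, that is 1-(triisopropylsilyloxy)prop-1-yne | CC#CO[Si](C(C)C)(C(C)C)C(C)C | intermediate
15 | 2-({3-butanoyl-6-methoxy-2,5-dimethyl-4-[(triisopropylsilyl)oxy]phenyl}methyl)-3-[(triisopropylsilyl)oxy]buta-1,3-dien-1-one (formed in the flask) | CCCC(=O)c1c(C)c(CC(=C=O)C(=C)O[Si](C(C)C)(C(C)C)C(C)C)c(OC)c(C)c1O[Si](C(C)C)(C(C)C)C(C)C | intermediate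
16 | racemic 4-({3-butanoyl-6-methoxy-2,5-dimethyl-4-[(triisopropylsilyl)oxy]phenyl}methyl)-2-methyl-3-[(triisopropylsilyl)oxy]-4-{1-[(triisopropylsilyl)oxy]ethenyl}cyclobut-2-en-1-one (formed in the flask) | CCCC(=O)c1c(C)c(CC2(C(=C)O[Si](C(C)C)(C(C)C)C(C)C)C(=O)C(C)=C2O[Si](C(C)C)(C(C)C)C(C)C)c(OC)c(C)c1O[Si](C(C)C)(C(C)C)C(C)C | intermediate
17 | (3E)-4-({3-butanoyl-6-methoxy-2,5-dimethyl-4-[(triisopropylsilyl)oxy]phenyl}methyl)-2-methyl-3,5-bis[(triisopropylsilyl)oxy]hexa-1,3,5-trien-1-one (formed in the flask) | CCCC(=O)c1c(C)c(C/C(C(=C)O[Si](C(C)C)(C(C)C)C(C)C)=C(\O[Si](C(C)C)(C(C)C)C(C)C)C(C)=C=O)c(OC)c(C)c1O[Si](C(C)C)(C(C)C)C(C)C | intermediate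
18 | 4-({3-butanoyl-6-methoxy-2,5-dimethyl-4-[(triisopropylsilyl)oxy]phenyl}methyl)-2-methyl-3,5-bis[(triisopropylsilyl)oxy]cyclohexa-2,4-dien-1-one (formed in the flask) | CCCC(=O)c1c(C)c(CC2=C(O[Si](C(C)C)(C(C)C)C(C)C)CC(=O)C(C)=C2O[Si](C(C)C)(C(C)C)C(C)C)c(OC)c(C)c1O[Si](C(C)C)(C(C)C)C(C)C | intermediate
19 | 1-[5-({4-hydroxy-3-methyl-2,6-bis[(triisopropylsilyl)oxy]phenyl}methyl)-4-methoxy-3,6-dimethyl-2-[(triisopropylsilyl)oxy]phenyl]butan-1-one | CCCC(=O)c1c(C)c(Cc2c(O[Si](C(C)C)(C(C)C)C(C)C)c(C)c(O)cc2O[Si](C(C)C)(C(C)C)C(C)C)c(OC)c(C)c1O[Si](C(C)C)(C(C)C)C(C)C | intermediate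
20 | 1-{2-hydroxy-4-methoxy-3,6-dimethyl-5-[(2,4,6-trihydroxy-3-methylphenyl)methyl]phenyl}butan-1-one | CCCC(=O)c1c(C)c(Cc2c(O)c(C)c(O)cc2O)c(OC)c(C)c1O | intermediate
21 | 1-{3-[(3-butanoyl-4-hydroxy-6-methoxy-2,5-dimethylphenyl)methyl]-2,4,6-trihydroxy-5-methylphenyl}butan-1-one | CCCC(=O)c1c(C)c(Cc2c(O)c(C)c(O)c(C(=O)CCC)c2O)c(OC)c(C)c1O | target

Total step count: 10. Longest linear sequence: 8 steps (steps 1, 2, 3, 5, 6, 8, 9 and 10, from compound 1); steps 4 and 7 are side branches.

Steps most likely to fail

Step 8 (bears the label). The first ring opening may be too slow below the temperature at which the silyloxyalkyne isomerises to a silylketene, or the ketene intermediates may be lost to dimerisation before they meet the alkyne. The fallback gives up the benzannulation and brings ring B in as a finished acylphloroglucinol, which is known chemistry. 2-Methylbenzene-1,3,5-triol is acylated with 2 (AlCl3, PhNO2) at one of its two equivalent free positions to give 1-(2,4,6-trihydroxy-3-methylphenyl)butan-1-one F1. F1 is then benzylated at its single remaining ring carbon by quinone methide 8, released from chloride 5 with iPr2NEt in MeCN. The fallback sets out from 5 and comes back to the route at target 21; steps 4 and 6 to 10 are then not needed.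

Step 5. C-alkylation may lose to double alkylation or to decay of the small-ring enolate before it meets the quinone methide. The fallback replaces the alkyl halide by an aldehyde. Setting out from 4, Rieche formylation (Cl2CHOMe, TiCl4, CH2Cl2, 0 °C) at the same free ring carbon should give 3-butanoyl-4-hydroxy-6-methoxy-2,5-dimethylbenzaldehyde F2. L-Proline-catalysed Knoevenagel condensation of F2 with 7, run in the presence of diethyl 2,6-dimethyl-1,4-dihydropyridine-3,5-dicarboxylate, should pass through 2-[(3-butanoyl-4-hydroxy-6-methoxy-2,5-dimethylphenyl)methylidene]cyclobutane-1,3-dione F3, which is reduced in the same flask by hydride transfer (three-component reductive alkylation of a cyclic 1,3-dione). The fallback comes back to the route at 9.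

Step 10. The Lewis acid may cleave or scramble the methylene bridge through ipso-protonation of ring B and loss of the ring A benzyl cation, or acylation may stop at oxygen. The fallback changes the electrophile to a nitrile. Setting out from 20, a Houben–Hoesch reaction with butanenitrile (ZnCl2, HCl gas, Et2O, 0 °C) should precipitate 1-{3-[(3-butanoyl-4-hydroxy-6-methoxy-2,5-dimethylphenyl)methyl]-2,4,6-trihydroxy-5-methylphenyl}butan-1-iminium chloride F4, and warming F4 in water hydrolyses it to the ketone. The fallback comes back to the route at 21.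

Further compounds
F1 | step 8 | 1-(2,4,6-trihydroxy-3-methylphenyl)butan-1-one | CCCC(=O)c1c(O)c(C)c(O)cc1O
F2 | step 5 | 3-butanoyl-4-hydroxy-6-methoxy-2,5-dimethylbenzaldehyde | CCCC(=O)c1c(C)c(C=O)c(OC)c(C)c1O
F3 | step 5 | 2-[(3-butanoyl-4-hydroxy-6-methoxy-2,5-dimethylphenyl)methylidene]cyclobutane-1,3-dione | CCCC(=O)c1c(C)c(C=C2C(=O)CC2=O)c(OC)c(C)c1O
F4 | step 10 | 1-{3-[(3-butanoyl-4-hydroxy-6-methoxy-2,5-dimethylphenyl)methyl]-2,4,6-trihydroxy-5-methylphenyl}butan-1-iminium chloride | CCCC(=[NH2+])c1c(O)c(C)c(O)c(Cc2c(C)c(C(=O)CCC)c(O)c(C)c2OC)c1O.[Cl-]
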